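**Assumption:** the SMILES has no stereodescriptor (no stereocentre, biaryl axis unspecified), so the target is made as drawn with the axis formed without control; the free triacid lactonises easily and is handled cold and neutral.

**Retrosynthetic overview**
1. Valoneic acid 12 comes from the octa-O-benzyl trimethyl ester 10 by saponification and global hydrogenolysis, so no free phenol ever sits next to a free acid until the last step.
2. The ring B–ring C biaryl bond is made by an intermolecular Michael addition of the symmetric resorcinol 7 (ring C) to the o-quinone 8 of the ring A–O–ring B catechol 6.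
3. The ring A–O–ring B diaryl ether is made by Ullmann coupling of iodide 3 (ring A) with phenol 4 (ring B).
4. All three rings are methyl gallate 1; no ring is built de novo. Order: ring A–O–ring B first, then ring C.

**Route**

Step 1
Reactants: 1 methyl gallate (methyl 3,4,5-trihydroxybenzoate)
Product: 2 methyl 3,4,5-tris(benzyloxy)benzoate
Conditions: BnBr (3.5 equiv), K2CO3, DMF, 60 °C
Reagents that add atoms: benzyl bromide, BrCc1ccccc1
Why: Williamson ether synthesis on three acidic phenols with a reactive benzylic halide is exhaustive under these conditions and leaves the methyl ester intact.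

Step 2
Reactants: 2 methyl 3,4,5-tris(benzyloxy)benzoate
Product: 3 methyl 3,4,5-tris(benzyloxy)-2-iodobenzoate
Conditions: I2 (1.1 equiv), CF3CO2Ag (1.1 equiv), CHCl3, rt
Reagents that add atoms: iodine, II
Why: Electrophilic aromatic iodination by the I+ equivalent from I2/CF3CO2Ag goes to the only free ring position type (C2 and C6 are equivalent) of the trialkoxy ring, and the first iodine deactivates and shields against a second.

Step 3
Reactants: 1 methyl gallate
Product: 4 methyl 7-hydroxy-2,2-diphenyl-1,3-benzodioxole-5-carboxylate (methyl 3,4-O-diphenylmethylenegallate)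
Conditions: Ph2CCl2 (1.2 equiv), neat, 170 °C, 15 min
Reagents that add atoms: dichlorodiphenylmethane, ClC(Cl)(c1ccccc1)c1ccccc1
Why: Catechol ketalisation (diphenylmethylene acetal formation) can only bridge two adjacent hydroxyls, and by symmetry either pair gives the same product with one free OH left for the ether bond.

Step 4
Reactants: 3 methyl 3,4,5-tris(benzyloxy)-2-iodobenzoate; 4 methyl 7-hydroxy-2,2-diphenyl-1,3-benzodioxole-5-carboxylate
Product: 5 methyl 3,4,5-tris(benzyloxy)-2-{[6-(methoxycarbonyl)-2,2-diphenyl-1,3-benzodioxol-4-yl]oxy}benzoate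
Conditions: CuI (20 mol %), picolinic acid (40 mol %), K3PO4 (2 equiv), DMSO, 90 °C
Reagents that add atoms: none
Why: Ullmann-type C–O coupling is favoured by the ortho ester of the aryl iodide, and the picolinic acid ligand tolerates the ortho-substituted partners, while ketal, benzyl ethers and esters are stable to the mild base.

Step 5
Reactants: 5 the diaryl ether ketal
Product: 6 methyl 3,4,5-tris(benzyloxy)-2-[2,3-dihydroxy-5-(methoxycarbonyl)phenoxy]benzoate
Conditions: AcOH/H2O (4:1), 100 °C
Reagents that add atoms: none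
Why: Acid-catalysed ketal hydrolysis frees the ring B catechol, while benzyl aryl ethers, the diaryl ether and the methyl esters survive hot aqueous acetic acid.

Step 6
Reactants: 1 methyl gallate
Product: 7 methyl 4-(benzyloxy)-3,5-dihydroxybenzoate
Conditions: BnBr (1.0 equiv), KHCO3, KI (cat.), DMF, rt
Reagents that add atoms: benzyl bromide, BrCc1ccccc1
Why: Chemoselective Williamson mono-etherification occurs because the weak base ionises only the most acidic 4-OH (para to the ester), giving a symmetric resorcinol that cannot be oxidised to a quinone.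

Step 7
Reactants: 6 methyl 3,4,5-tris(benzyloxy)-2-[2,3-dihydroxy-5-(methoxycarbonyl)phenoxy]benzoate; 7 methyl 4-(benzyloxy)-3,5-dihydroxybenzoate (3 equiv)
Product: 9 dimethyl 5'-(benzyloxy)-4',5,6,6'-tetrahydroxy-4-[2,3,4-tris(benzyloxy)-6-(methoxycarbonyl)phenoxy]biphenyl-2,2'-dicarboxylate, via o-quinone 8 (not isolated)
Conditions: o-chloranil (1.0 equiv), CH2Cl2–MeCN, −40 °C, 30 min; then added slowly to 7, (PhO)2P(O)OH (10 mol %), −40 → 0 °C
Reagents that add atoms: none
Why: Oxidation gives the electron-poor o-quinone 8, whose CH next to the quinone carbonyl is the beta carbon of the ring acrylate and the vinylogous acceptor position of the far carbonyl (the other CH is deactivated by the aryloxy donor and shielded by ring A), so the doubly OH-activated C2 of symmetric 7 adds there in a Brønsted acid-catalysed Michael (conjugate) addition and tautomerisation restores both aromatic rings, with no stereocentre formed and the new biaryl axis left uncontrolled.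

Step 8
Reactants: 9 the tetrahydroxy biaryl
Product: 10 dimethyl 4',5,5',6,6'-pentakis(benzyloxy)-4-[2,3,4-tris(benzyloxy)-6-(methoxycarbonyl)phenoxy]biphenyl-2,2'-dicarboxylate (octa-O-benzylvaloneic acid trimethyl ester)
Conditions: BnBr (6 equiv), K2CO3, n-Bu4NI (cat.), DMF, rt
Reagents that add atoms: benzyl bromide, BrCc1ccccc1
Why: Williamson ether synthesis with excess reactive bromide at room temperature caps all four phenols faster than the phenoxides next to the axis can attack the neighbouring ester.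

Step 9
Reactants: 10 octa-O-benzylvaloneic acid trimethyl ester
Product: 11 4',5,5',6,6'-pentakis(benzyloxy)-4-[2,3,4-tris(benzyloxy)-6-carboxyphenoxy]biphenyl-2,2'-dicarboxylic acid (octa-O-benzylvaloneic acid)
Conditions: KOH (excess), dioxane/MeOH/H2O, 90 °C; then 1 M HCl, 0 °C
Reagents that add atoms: potassium hydroxide, [K+].[OH-] (its oxygen becomes the OH of each carboxyl group)
Why: Saponification (acyl-oxygen ester hydrolysis) of the three hindered methyl esters is forced by hot excess hydroxide, and with every phenol benzylated no lactone can form on acidification.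

Step 10
Reactants: 11 octa-O-benzylvaloneic acid
Product: 12 valoneic acid, 4-(6-carboxy-2,3,4-trihydroxyphenoxy)-4',5,5',6,6'-pentahydroxybiphenyl-2,2'-dicarboxylic acid
Conditions: H2 (1 atm), 10% Pd/C, THF, rt
Reagents that add atoms: none
Why: Catalytic hydrogenolysis removes all eight benzyl ethers under neutral conditions at room temperature, which releases the free triacid without the acid or heat that would drive lactonisation.

**Compound list**
1 | methyl gallate (methyl 3,4,5-trihydroxybenzoate) | COC(=O)c1cc(O)c(O)c(O)c1 | starting material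
2 | methyl 3,4,5-tris(benzyloxy)benzoate | COC(=O)c1cc(OCc2ccccc2)c(OCc2ccccc2)c(OCc2ccccc2)c1 | intermediate
3 | methyl 3,4,5-tris(benzyloxy)-2-iodobenzoate | COC(=O)c1cc(OCc2ccccc2)c(OCc2ccccc2)c(OCc2ccccc2)c1I | intermediate
4 | methyl 7-hydroxy-2,2-diphenyl-1,3-benzodioxole-5-carboxylate | COC(=O)c1cc(O)c2OC(c3ccccc3)(c3ccccc3)Oc2c1 | intermediate
5 | methyl 3,4,5-tris(benzyloxy)-2-{[6-(methoxycarbonyl)-2,2-diphenyl-1,3-benzodioxol-4-yl]oxy}benzoate | COC(=O)c1cc(OCc2ccccc2)c(OCc2ccccc2)c(OCc2ccccc2)c1Oc1cc(C(=O)OC)cc2OC(c3ccccc3)(c3ccccc3)Oc12 | intermediate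
6 | methyl 3,4,5-tris(benzyloxy)-2-[2,3-dihydroxy-5-(methoxycarbonyl)phenoxy]benzoate | COC(=O)c1cc(OCc2ccccc2)c(OCc2ccccc2)c(OCc2ccccc2)c1Oc1cc(C(=O)OC)cc(O)c1O | intermediate
7 | methyl 4-(benzyloxy)-3,5-dihydroxybenzoate | COC(=O)c1cc(O)c(OCc2ccccc2)c(O)c1 | intermediate
8 | methyl 3,4,5-tris(benzyloxy)-2-{[3-(methoxycarbonyl)-5,6-dioxocyclohexa-1,3-dien-1-yl]oxy}benzoate (o-quinone, not isolated) | COC(=O)c1cc(OCc2ccccc2)c(OCc2ccccc2)c(OCc2ccccc2)c1OC1=CC(C(=O)OC)=CC(=O)C1=O | intermediate
9 | dimethyl 5'-(benzyloxy)-4',5,6,6'-tetrahydroxy-4-[2,3,4-tris(benzyloxy)-6-(methoxycarbonyl)phenoxy]biphenyl-2,2'-dicarboxylate (axis uncontrolled) | COC(=O)c1cc(OCc2ccccc2)c(OCc2ccccc2)c(OCc2ccccc2)c1Oc1cc(C(=O)OC)c(-c2c(C(=O)OC)cc(O)c(OCc3ccccc3)c2O)c(O)c1O | intermediate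
10 | dimethyl 4',5,5',6,6'-pentakis(benzyloxy)-4-[2,3,4-tris(benzyloxy)-6-(methoxycarbonyl)phenoxy]biphenyl-2,2'-dicarboxylate | COC(=O)c1cc(OCc2ccccc2)c(OCc2ccccc2)c(OCc2ccccc2)c1Oc1cc(C(=O)OC)c(-c2c(C(=O)OC)cc(OCc3ccccc3)c(OCc3ccccc3)c2OCc2ccccc2)c(OCc2ccccc2)c1OCc1ccccc1 | intermediate
11 | 4',5,5',6,6'-pentakis(benzyloxy)-4-[2,3,4-tris(benzyloxy)-6-carboxyphenoxy]biphenyl-2,2'-dicarboxylic acid | OC(=O)c1cc(OCc2ccccc2)c(OCc2ccccc2)c(OCc2ccccc2)c1Oc1cc(C(=O)O)c(-c2c(C(=O)O)cc(OCc3ccccc3)c(OCc3ccccc3)c2OCc2ccccc2)c(OCc2ccccc2)c1OCc1ccccc1 | intermediate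
12 | valoneic acid | O=C(O)c1cc(O)c(O)c(O)c1Oc1cc(C(=O)O)c(-c2c(C(=O)O)cc(O)c(O)c2O)c(O)c1O | target

**Totals**
Total step count: 10. Longest linear sequence: 8 steps (1 → 2 → 3 → 5 → 6 → 9 → 10 → 11 → 12; steps 1, 2, 4, 5, 7, 8, 9, 10).

**Three steps most likely to fail**

Step 7 (Michael addition to the o-quinone). The regiochemistry at the quinone is argued from electronics and sterics, not demonstrated. The quinone 8 may also dimerise, oxidise the product 9, or be attacked through oxygen, and the ester-bearing resorcinol 7 is only a moderate carbon nucleophile. Fallback: set out from 7 and form the biaryl bond first by copper-mediated oxidative phenol coupling (CuCl2, n-BuNH2, MeOH, rt). The substrate is symmetric, so there is no regiochemical question, and the product is dimethyl 5,5'-bis(benzyloxy)-4,4',6,6'-tetrahydroxybiphenyl-2,2'-dicarboxylate F1. Mono-O-arylation of one of its two unhindered 4-hydroxyls with iodide 3 (CuI, picolinic acid, K3PO4, DMSO, 90 °C, F1 in excess and recycled) gives dimethyl 5,5'-bis(benzyloxy)-4',6,6'-trihydroxy-4-[2,3,4-tris(benzyloxy)-6-(methoxycarbonyl)phenoxy]biphenyl-2,2'-dicarboxylate F2. Benzylation of its three phenols (BnBr, K2CO3, DMF) comes back to the route at 10.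

Step 4 (Ullmann ether coupling). The iodide is di-ortho-substituted and electron-rich, so coupling may be slow and hydrodeiodination may compete. Fallback: set out from 3 and switch to metal-free O-arylation with a diaryliodonium salt. Oxidation of 3 with mCPBA/TsOH·H2O in MeCN followed by 1,3,5-trimethoxybenzene gives [2,3,4-tris(benzyloxy)-6-(methoxycarbonyl)phenyl](2,4,6-trimethoxyphenyl)iodonium tosylate F3. With phenol 4 and K2CO3 in toluene at 50 °C this transfers the ortho-substituted ring A aryl group (the trimethoxyphenyl group stays on iodine) and comes back to the route at 5.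

Step 8 (perbenzylation). The two hydroxyls next to the biaryl axis are hindered, and their phenoxides can close six-membered lactones onto the neighbouring methyl esters before they are alkylated. Fallback: set out from 9 and make lactonisation the intended path. Heating with TsOH (cat.) in toluene at 90 °C closes both lactones to the valoneic acid dilactone derivative methyl 3,4,5-tris(benzyloxy)-2-{[8-(benzyloxy)-3,7-dihydroxy-5,10-dioxo-5,10-dihydrochromeno[5,4,3-cde]chromen-2-yl]oxy}benzoate F4. Exhaustive alkaline benzylation (BnCl, KOH, n-Bu4NI cat., aqueous DMSO, 70 °C, argon) opens both lactones, saponifies the ring A ester and alkylates every phenoxide and carboxylate to give octa-O-benzylvaloneic acid tribenzyl ester F5. Hydrogenolysis (H2, 10% Pd/C, THF, rt) then comes back to the route at 12.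

**Further compounds**
F1 | step 7 | dimethyl 5,5'-bis(benzyloxy)-4,4',6,6'-tetrahydroxybiphenyl-2,2'-dicarboxylate | COC(=O)c1cc(O)c(OCc2ccccc2)c(O)c1-c1c(C(=O)OC)cc(O)c(OCc2ccccc2)c1O
F2 | step 7 | dimethyl 5,5'-bis(benzyloxy)-4',6,6'-trihydroxy-4-[2,3,4-tris(benzyloxy)-6-(methoxycarbonyl)phenoxy]biphenyl-2,2'-dicarboxylate | COC(=O)c1cc(OCc2ccccc2)c(OCc2ccccc2)c(OCc2ccccc2)c1Oc1cc(C(=O)OC)c(-c2c(C(=O)OC)cc(O)c(OCc3ccccc3)c2O)c(O)c1OCc1ccccc1
F3 | step 4 | [2,3,4-tris(benzyloxy)-6-(methoxycarbonyl)phenyl](2,4,6-trimethoxyphenyl)iodonium tosylate | COC(=O)c1cc(OCc2ccccc2)c(OCc2ccccc2)c(OCc2ccccc2)c1[I+]c1c(OC)cc(OC)cc1OC.Cc1ccc(cc1)S([O-])(=O)=O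
F4 | step 8 | methyl 3,4,5-tris(benzyloxy)-2-{[8-(benzyloxy)-3,7-dihydroxy-5,10-dioxo-5,10-dihydrochromeno[5,4,3-cde]chromen-2-yl]oxy}benzoate | O=C1Oc2c(OCc4ccccc4)c(O)cc3c2-c2c1cc(Oc4c(cc(OCc5ccccc5)c(OCc5ccccc5)c4OCc4ccccc4)C(=O)OC)c(O)c2OC3=O
F5 | step 8 | octa-O-benzylvaloneic acid tribenzyl ester | O=C(OCc1ccccc1)c1cc(OCc2ccccc2)c(OCc2ccccc2)c(OCc2ccccc2)c1Oc1cc(C(=O)OCc2ccccc2)c(-c2c(C(=O)OCc3ccccc3)cc(OCc3ccccc3)c(OCc3ccccc3)c2OCc2ccccc2)c(OCc2ccccc2)c1OCc1ccccc1
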